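The depside is cut at its aryl ester into a ring B phenol and a ring A keto acid. Ring A is built on its ortho pair: the carboxyl carbon on C1 and the CH2 of the 2-oxopentyl chain on C6, with the C2 oxygen beside C1. One aryne insertion into a C–C bond of dimethyl malonate forms both ring-to-carbon bonds at once, the C2 oxygen steering the carboxyl to C1. The aryne precursor is an ortho-silyl aryl triflate carrying both oxygens as methyl ethers, so the phenol it comes from is symmetric. The homophthalate is then turned into an isocoumarin, unmasked at C2–OH, opened and esterified.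

Key step: step 4

Remark: the target has no stereocentre; ring A is numbered from the carbon bearing the carboxyl (C1), with the hydroxyl on C2, the methoxy group on C4 and the 2-oxopentyl chain on C6.

Step 1
Reactants: 1 3,5-dimethoxyphenol
Product: 2 2-bromo-3,5-dimethoxyphenol
Conditions: NBS (1.0 equiv), CH2Cl2, −78 °C → rt
Reagents that add atoms: N-bromosuccinimide, O=C1CCC(=O)N1Br
Why: Electrophilic aromatic bromination in which the free hydroxyl is the strongest activator and cold NBS delivers bromine to its ortho carbon, the two ortho positions being equivalent by symmetry and one equivalent of reagent stopping at the monobromide.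

Step 2
Reactants: 2 2-bromo-3,5-dimethoxyphenol
Product: 3 (2-bromo-3,5-dimethoxyphenoxy)trimethylsilane
Conditions: HMDS, THF, 70 °C; evaporate
Reagents that add atoms: hexamethyldisilazane, C[Si](C)(C)N[Si](C)(C)C
Why: O-silylation of a phenol with HMDS, which gives only ammonia beside the product so that the moisture-sensitive silyl ether can be used directly after evaporation.

Step 3
Reactants: 3 (2-bromo-3,5-dimethoxyphenoxy)trimethylsilane
Product: 5 3,5-dimethoxy-2-(trimethylsilyl)phenyl trifluoromethanesulfonate, via lithium 3,5-dimethoxy-2-(trimethylsilyl)phenoxide 4 (not isolated)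
Conditions: n-BuLi, THF, −100 → −78 °C; then Tf2O, −100 °C → rt
Reagents that add atoms: trifluoromethanesulfonic anhydride, O=S(=O)(OS(=O)(=O)C(F)(F)F)C(F)(F)F
Why: Bromine–lithium exchange gives an aryllithium that takes the silyl group from the neighbouring oxygen in a retro-Brook 1,3 oxygen-to-carbon shift, and the phenoxide so formed is trapped by O-sulfonylation.

Step 4
Reactants: 5 3,5-dimethoxy-2-(trimethylsilyl)phenyl trifluoromethanesulfonate; 6 dimethyl malonate
Product: 8 methyl 2,4-dimethoxy-6-(2-methoxy-2-oxoethyl)benzoate, via 3,5-dimethoxybenzyne 7 (not isolated)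
Conditions: 6 (2 equiv), KF, 18-crown-6, THF, 0 °C → rt, 5 added slowly
Reagents that add atoms: none
Why: Fluoride attacks silicon and triflate leaves from the neighbouring carbon to give aryne 7; the malonate anion adds to the aryne carbon remote from the flanking methoxy group, the aryl anion next to that methoxy group closes onto one ester carbonyl to a benzocyclobutenoxide, and strain-driven cleavage of the old malonate C–C bond leaves an ester enolate that is protonated to 8. The closest known reaction type is aryne insertion into the C–C sigma bond of malonates and beta-keto esters (aryne acyl-alkylation). The only ring formed is the transient four-membered one, closed in a 4-exo-trig mode and reopened in the same operation, so 8 contains no new ring. No stereocentre is created. The selectivity needed is the regiochemistry of the first addition; the methoxy group beside the triple bond secures it by polarising the aryne so that negative charge develops on the carbon next to the C–O bond, which places the carboxyl carbon beside oxygen and the CH2 on the far side.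

Step 5
Reactants: 8 methyl 2,4-dimethoxy-6-(2-methoxy-2-oxoethyl)benzoate
Product: 9 2-(carboxymethyl)-4,6-dimethoxybenzoic acid
Conditions: KOH, MeOH/H2O, reflux; then HCl, 0 °C
Reagents that add atoms: water, O (delivered as hydroxide from KOH)
Why: Saponification of both esters, where excess hot hydroxide is needed for the benzoate flanked by two ortho substituents and the aryl methyl ethers are inert to base.

Step 6
Reactants: 9 2-(carboxymethyl)-4,6-dimethoxybenzoic acid; 10 butanoyl chloride
Product: 13 6,8-dimethoxy-3-propyl-1H-isochromen-1-one, via 6,8-dimethoxyisochromane-1,3-dione 11 (not isolated), via 4-butanoyl-6,8-dimethoxyisochromane-1,3-dione 12 (not isolated)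
Conditions: 10 (4 equiv), neat, reflux with the bath raised to 200 °C, 4 h
Reagents that add atoms: none
Why: Thermal condensation of a homophthalic acid with an acyl chloride, in which the acid chloride dehydrates 9 to anhydride 11, the enolisable C4 of 11 is C-acylated to 12, and at high temperature the enol oxygen of the new acyl group lactonises onto the aryl carbonyl while the former acetic acid carboxyl leaves as CO2.

Step 7
Reactants: 13 6,8-dimethoxy-3-propyl-1H-isochromen-1-one
Product: 14 8-hydroxy-6-methoxy-3-propyl-1H-isochromen-1-one
Conditions: BCl3 (1 M in CH2Cl2), CH2Cl2, −78 → 0 °C; then H2O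
Reagents that add atoms: none
Why: Chelation-controlled Lewis acid ether cleavage, in which BCl3 bridges the lactone carbonyl and the peri methoxy oxygen on C8 in a six-membered chelate so that chloride removes only that methyl group, the C6 ether having no carbonyl neighbour.

Step 8
Reactants: 14 8-hydroxy-6-methoxy-3-propyl-1H-isochromen-1-one
Product: 15 2-hydroxy-4-methoxy-6-(2-oxopentyl)benzoic acid
Conditions: KOH (5% aq.), EtOH, reflux; then dilute HCl to pH 2–3, 0 °C
Reagents that add atoms: water, O (delivered as hydroxide from KOH)
Why: Alkaline hydrolysis of an enol lactone, where hydroxide opens the isocoumarin at C1 to the carboxylate and an enolate that is protonated to the 2-oxopentyl ketone, cold acidification avoiding relactonisation and decarboxylation.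

Step 9
Reactants: 16 5-propylresorcinol
Product: 17 2,4-dihydroxy-6-propylbenzoic acid
Conditions: MeOMgOCO2Me (2 M in DMF), 120 °C; then cold dilute HCl
Reagents that add atoms: magnesium methyl carbonate (MeOMgOCO2Me), COC(=O)O[Mg]OC
Why: Stiles carboxylation (a Kolbe–Schmitt type reaction), in which the magnesium phenoxide delivers CO2 to the ring carbon that is ortho to one oxygen and para to the other and the product is held as a magnesium salicylate chelate until work-up.

Step 10
Reactants: 17 2,4-dihydroxy-6-propylbenzoic acid
Product: 18 benzyl 2,4-dihydroxy-6-propylbenzoate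
Conditions: BnBr, KHCO3, DMF, rt
Reagents that add atoms: benzyl bromide, BrCc1ccccc1
Why: SN2 O-alkylation of the carboxylate, since hydrogencarbonate deprotonates only the carboxylic acid and leaves both phenols protonated and unreactive.

Step 11
Reactants: 15 2-hydroxy-4-methoxy-6-(2-oxopentyl)benzoic acid; 18 benzyl 2,4-dihydroxy-6-propylbenzoate
Product: 19 benzyl 2-hydroxy-4-{[2-hydroxy-4-methoxy-6-(2-oxopentyl)benzoyl]oxy}-6-propylbenzoate
Conditions: DCC (1.1 equiv), DMAP (5 mol%), CH2Cl2, 0 °C → rt
Reagents that add atoms: none
Why: Steglich carbodiimide esterification, in which only the C4 hydroxyl of 18 is acylated because the C2 hydroxyl of each ring is hydrogen-bonded to its ortho carbonyl, the neutral cold conditions being chosen to keep the ketone from enolising onto the activated carboxyl.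

Step 12
Reactants: 19 benzyl 2-hydroxy-4-{[2-hydroxy-4-methoxy-6-(2-oxopentyl)benzoyl]oxy}-6-propylbenzoate
Product: 20 2-hydroxy-4-{[2-hydroxy-4-methoxy-6-(2-oxopentyl)benzoyl]oxy}-6-propylbenzoic acid
Conditions: H2 (1 atm), 10% Pd/C, EtOAc, rt
Reagents that add atoms: none
Why: Catalytic hydrogenolysis of the benzyl ester, which leaves the aryl ester, the aliphatic ketone and the methyl ether untouched and needs neither acid nor base, so the base-labile depside link and the decarboxylation-prone salicylic acid should survive.

Compound list
1 | 3,5-dimethoxyphenol | COc1cc(O)cc(OC)c1 | starting material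
2 | 2-bromo-3,5-dimethoxyphenol | COc1cc(O)c(Br)c(OC)c1 | intermediate
3 | (2-bromo-3,5-dimethoxyphenoxy)trimethylsilane | COc1cc(O[Si](C)(C)C)c(Br)c(OC)c1 | intermediate
4 | lithium 3,5-dimethoxy-2-(trimethylsilyl)phenoxide | [Li+].[O-]c1cc(OC)cc(OC)c1[Si](C)(C)C | intermediate (not isolated)
5 | 3,5-dimethoxy-2-(trimethylsilyl)phenyl trifluoromethanesulfonate | COc1cc(OC)c([Si](C)(C)C)c(OS(=O)(=O)C(F)(F)F)c1 | intermediate
6 | dimethyl malonate | COC(=O)CC(=O)OC | starting material
7 | 3,5-dimethoxybenzyne | COC1=CC(OC)=CC#C1 | intermediate (not isolated)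
8 | methyl 2,4-dimethoxy-6-(2-methoxy-2-oxoethyl)benzoate | COC(=O)Cc1cc(OC)cc(OC)c1C(=O)OC | intermediate
9 | 2-(carboxymethyl)-4,6-dimethoxybenzoic acid | OC(=O)Cc1cc(OC)cc(OC)c1C(=O)O | intermediate
10 | butanoyl chloride | CCCC(=O)Cl | starting material
11 | 6,8-dimethoxyisochromane-1,3-dione | COc1cc2CC(=O)OC(=O)c2c(OC)c1 | intermediate (not isolated)
12 | 4-butanoyl-6,8-dimethoxyisochromane-1,3-dione | CCCC(=O)C1C(=O)OC(=O)c2c(OC)cc(OC)cc21 | intermediate (not isolated)
13 | 6,8-dimethoxy-3-propyl-1H-isochromen-1-one | CCCC1=Cc2cc(OC)cc(OC)c2C(=O)O1 | intermediate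
14 | 8-hydroxy-6-methoxy-3-propyl-1H-isochromen-1-one | CCCC1=Cc2cc(OC)cc(O)c2C(=O)O1 | intermediate
15 | 2-hydroxy-4-methoxy-6-(2-oxopentyl)benzoic acid | CCCC(=O)Cc1cc(OC)cc(O)c1C(=O)O | intermediate
16 | 5-propylresorcinol | CCCc1cc(O)cc(O)c1 | starting material
17 | 2,4-dihydroxy-6-propylbenzoic acid | CCCc1cc(O)cc(O)c1C(=O)O | intermediate
18 | benzyl 2,4-dihydroxy-6-propylbenzoate | CCCc1cc(O)cc(O)c1C(=O)OCc1ccccc1 | intermediate
19 | benzyl 2-hydroxy-4-{[2-hydroxy-4-methoxy-6-(2-oxopentyl)benzoyl]oxy}-6-propylbenzoate | CCCC(=O)Cc1cc(OC)cc(O)c1C(=O)Oc1cc(O)c(C(=O)OCc2ccccc2)c(CCC)c1 | intermediate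
20 | 2-hydroxy-4-{[2-hydroxy-4-methoxy-6-(2-oxopentyl)benzoyl]oxy}-6-propylbenzoic acid | CCCC(=O)Cc1cc(OC)cc(O)c1C(=O)Oc1cc(O)c(C(=O)O)c(CCC)c1 | target

Total steps: 12. Longest linear sequence: 10 (steps 1 to 8, then 11 and 12); steps 9 and 10 form the ring B branch.

Steps most likely to fail

Step 4. The aryl anion may be protonated before it closes onto the ester, which gives plain C-arylation of the malonate. The product enolate may also capture a second aryne, and regiocontrol of the first addition may erode if the mixture warms. Fallback: the same ortho pair is built without an aryne, by formylation and oxidation. It sets out from no numbered compound (1 to 8 are bypassed) but from commercial methyl 2-(3,5-dimethoxyphenyl)acetate F1, and comes back to the route at 9. Vilsmeier–Haack formylation (POCl3, DMF) should go to the ring carbon ortho to the CH2 and para to a methoxy group, giving methyl 2-(2-formyl-3,5-dimethoxyphenyl)acetate F2. Pinnick oxidation (NaClO2, NaH2PO4, 2-methyl-2-butene) then gives 2,4-dimethoxy-6-(2-methoxy-2-oxoethyl)benzoic acid F3. Saponification under the conditions of step 5 delivers 9.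

Step 11. Once the carboxyl is activated, the ketone enol may close onto it and return the isocoumarin faster than the hindered acyl group is transferred to the phenol. The same closure could expel the ring B phenol from the product if base is present. Fallback: the ketone is masked before the carboxyl is activated. It sets out from 15 and comes back at 19. The carboxylate of 15 is benzylated (BnBr, KHCO3, DMF) to benzyl 2-hydroxy-4-methoxy-6-(2-oxopentyl)benzoate F4. The ketone is converted into its dioxolane with 1,2-bis(trimethylsilyloxy)ethane and catalytic TMSOTf in CH2Cl2 at −78 °C, giving benzyl 2-hydroxy-4-methoxy-6-[(2-propyl-1,3-dioxolan-2-yl)methyl]benzoate F5. Hydrogenolysis (H2, Pd/C, EtOAc) frees 2-hydroxy-4-methoxy-6-[(2-propyl-1,3-dioxolan-2-yl)methyl]benzoic acid F6, which can no longer enolise. F6 is coupled at once with 18 (DCC, DMAP, CH2Cl2) to benzyl 2-hydroxy-4-({2-hydroxy-4-methoxy-6-[(2-propyl-1,3-dioxolan-2-yl)methyl]benzoyl}oxy)-6-propylbenzoate F7. Mild aqueous acid (PPTS, acetone/H2O) removes the dioxolane and returns 19.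

Step 9. Carboxylation may occur at the carbon between the two hydroxyls instead of the one between hydroxyl and propyl, conversion may stay incomplete, and the product may lose CO2 during acidic work-up. Fallback: ring B is assembled with the carboxyl already in place. It sets out from 6 and comes back at 17. Michael addition of 6 to (E)-hept-3-en-2-one F8 followed by Claisen ring closure (NaOMe, MeOH, reflux) gives methyl 2-hydroxy-4-oxo-6-propylcyclohex-2-ene-1-carboxylate F9, a stereoisomer mixture of no consequence. Bromination and dehydrobromination (Br2, DMF, 0 °C, then warming) aromatise it to methyl 2,4-dihydroxy-6-propylbenzoate F10, in which the carboxyl sits between hydroxyl and propyl by construction. Saponification (KOH, MeOH/H2O, reflux; cold acidification) gives 17.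

Further compounds
F1 | step 4 | methyl 2-(3,5-dimethoxyphenyl)acetate | COC(=O)Cc1cc(OC)cc(OC)c1
F2 | step 4 | methyl 2-(2-formyl-3,5-dimethoxyphenyl)acetate | COC(=O)Cc1cc(OC)cc(OC)c1C=O
F3 | step 4 | 2,4-dimethoxy-6-(2-methoxy-2-oxoethyl)benzoic acid | COC(=O)Cc1cc(OC)cc(OC)c1C(=O)O
F4 | step 11 | benzyl 2-hydroxy-4-methoxy-6-(2-oxopentyl)benzoate | CCCC(=O)Cc1cc(OC)cc(O)c1C(=O)OCc1ccccc1
F5 | step 11 | benzyl 2-hydroxy-4-methoxy-6-[(2-propyl-1,3-dioxolan-2-yl)methyl]benzoate | CCCC1(Cc2cc(OC)cc(O)c2C(=O)OCc2ccccc2)OCCO1
F6 | step 11 | 2-hydroxy-4-methoxy-6-[(2-propyl-1,3-dioxolan-2-yl)methyl]benzoic acid | CCCC1(Cc2cc(OC)cc(O)c2C(=O)O)OCCO1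
F7 | step 11 | benzyl 2-hydroxy-4-({2-hydroxy-4-methoxy-6-[(2-propyl-1,3-dioxolan-2-yl)methyl]benzoyl}oxy)-6-propylbenzoate | CCCC1(Cc2cc(OC)cc(O)c2C(=O)Oc2cc(O)c(C(=O)OCc3ccccc3)c(CCC)c2)OCCO1
F8 | step 9 | (E)-hept-3-en-2-one | CCC/C=C/C(C)=O
F9 | step 9 | methyl 2-hydroxy-4-oxo-6-propylcyclohex-2-ene-1-carboxylate | CCCC1CC(=O)C=C(O)C1C(=O)OC
F10 | step 9 | methyl 2,4-dihydroxy-6-propylbenzoate | CCCc1cc(O)cc(O)c1C(=O)OC
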